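**Retrosynthetic overview**
1. Target 14 ⇒ hydroxy lactone 12 by a C3–CH2OH disconnection (dianion aldol with formaldehyde, trans to the C4 oxygen).
2. 12 ⇒ (E)-β,γ-unsaturated acid 10: the only ring, the γ-lactone, is closed last-but-one by C–O bond formation (carboxylate-directed asymmetric epoxidation, then opening of the epoxide by the carboxyl at the tertiary carbon with inversion), which sets C4 and C5.
3. 10 ⇒ homoallylic alcohol 8 ⇒ enyne 5 (syn-carboalumination/ethylene oxide fixes the E trisubstituted alkene).
4. 5 ⇒ bromide 4 + acetylide; 4 ⇒ 10-bromodec-1-ene 1 + (E)-1-iodopent-1-ene 2 (B-alkyl Suzuki coupling fixes the remote E alkene).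

Assumption: (E)-1-iodopent-1-ene 2 is bought as a catalogue reagent; step 5 is written for the ligand enantiomer that gives 11 as drawn, and the sense of induction is checked in a first run.
Abbreviation: TIPS-pdp = C2-symmetric 1,1'-bis{[5-(triisopropylsilyl)pyridin-2-yl]methyl}-2,2'-bipyrrolidine.

**Step 1**
Reactants: 1 10-bromodec-1-ene; 2 (E)-1-iodopent-1-ene
Product: 4 (E)-1-bromopentadec-11-ene, via B-(10-bromodecyl)-9-BBN 3 (not isolated)
Conditions: 9-BBN (1.0 equiv), THF, 0 °C to rt; then 2 (1.1 equiv), PdCl2(dppf) (3 mol %), K3PO4 (3 M aq., 3 equiv), DMF, rt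
Reagents that add atoms: none
Why: B-alkyl Suzuki–Miyaura coupling: 9-BBN hydroborates only the terminal alkene (anti-Markovnikov), and zerovalent palladium inserts into the alkenyl C–I bond far faster than into the primary C–Br bond, so the bromide survives and the E geometry of 2 is transferred unchanged.

**Step 2**
Reactants: 4 (E)-1-bromopentadec-11-ene
Product: 5 (E)-heptadec-13-en-1-yne
Conditions: LiC≡CH·H2NCH2CH2NH2 (1.5 equiv), DMSO, 10 °C to rt
Reagents that add atoms: lithium acetylide ethylenediamine complex, [Li+].[C-]#C.NCCN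
Why: SN2 alkylation of acetylide by a primary bromide in DMSO; the isolated E alkene neither reacts nor migrates under these conditions.

**Step 3**
Reactants: 5 (E)-heptadec-13-en-1-yne
Product: 8 (3E,15E)-4-methylnonadeca-3,15-dien-1-ol, via alkenyldimethylalane 6 (not isolated), via lithium alkenylalanate 7 (not isolated)
Conditions: AlMe3 (2.0 equiv), Cp2ZrCl2 (0.2 equiv), CH2Cl2, 0 °C to rt; volatiles removed; hexane/THF, n-BuLi (1.0 equiv), −78 to 0 °C; ethylene oxide (3 equiv), −30 °C to rt; 1 M HCl, 0 °C
Reagents that add atoms: trimethylaluminium, C[Al](C)C; ethylene oxide, C1CO1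
Why: Negishi zirconium-catalysed carboalumination adds Me and Al syn across the terminal alkyne only (the internal alkene is inert), which fixes the E trisubstituted alkene in 6, and the ate complex 7 opens ethylene oxide with retention of the alkenyl geometry.

**Step 4**
Reactants: 8 (3E,15E)-4-methylnonadeca-3,15-dien-1-ol
Product: 10 (3E,15E)-4-methylnonadeca-3,15-dienoic acid, via dienal 9 (not isolated)
Conditions: TEMPO (0.2 equiv), PhI(OAc)2 (2.2 equiv), MeCN/H2O 1:1, rt
Reagents that add atoms: water, O
Why: TEMPO/oxoammonium oxidation in aqueous MeCN takes the primary alcohol through aldehyde 9 and its hydrate to the acid under near-neutral conditions that leave both alkenes alone and give the β,γ-double bond little chance to move into conjugation.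

**Step 5**
Reactants: 10 (3E,15E)-4-methylnonadeca-3,15-dienoic acid
Product: 12 (4S,5R)-4-hydroxy-5-methyl-5-[(E)-pentadec-11-en-1-yl]oxolan-2-one, via (3S,4S)-epoxy acid 11 (not isolated)
Conditions: Mn(OTf)2[TIPS-pdp] (2 mol %, as the appropriate single enantiomer), H2O2 (50% aq., 1.2 equiv, syringe pump 1 h), MeCN, −30 °C, no added carboxylic acid; then CSA (10 mol %), rt
Reagents that add atoms: hydrogen peroxide, OO
Why: Proposed new method: the substrate's own carboxylate takes the place of the usual carboxylic acid co-ligand on the chiral manganese aminopyridine catalyst, assists O–O heterolysis of the bound hydroperoxide to a pentavalent manganese oxo carboxylate and holds the C3=C4 alkene within reach of the oxo, so oxygen transfer is intramolecular, face-selective in the chiral pocket and confined to the proximal trisubstituted alkene (the remote trans-disubstituted alkene is untethered and a poor substrate for this catalyst class); the resulting (3S,4S)-epoxy acid 11 is then opened by its own carboxyl at the tertiary carbon (5-endo, acid-catalysed, inversion), which forms the C5–O lactone bond and gives C4 (S, from the epoxidation face) and C5 (R, from inversion) with OH cis to methyl, and the neutral lactone leaves the metal so the catalyst turns over; closest known reactions are manganese/H2O2/carboxylic acid asymmetric epoxidation, carboxylate-directed manganese-catalysed γ-C–H lactonization, and acid-mediated lactonization of 3,4-epoxy acids.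

**Step 6**
Reactants: 12 (4S,5R)-4-hydroxy-5-methyl-5-[(E)-pentadec-11-en-1-yl]oxolan-2-one
Product: 14 (3S,4S,5R)-4-hydroxy-3-(hydroxymethyl)-5-methyl-5-[(E)-pentadec-11-en-1-yl]oxolan-2-one, via dilithium dianion 13 (not isolated)
Conditions: LiN(i-Pr)2 (commercial solution, 2.3 equiv), THF, −78 to −40 °C; CH2O gas (from cracked paraformaldehyde, ca. 5 equiv), −78 to −40 °C; sat. aq. NH4Cl
Reagents that add atoms: formaldehyde, C=O
Why: Fráter–Seebach-type dianion aldol: formaldehyde attacks the enolate of 13 on the face anti to the C4 lithium alkoxide, giving the 3,4-trans product (3S), while the alkoxide resists β-elimination and C4 and C5 are untouched.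

**Compound list**
1 | 10-bromodec-1-ene | C=CCCCCCCCCBr | starting material
2 | (E)-1-iodopent-1-ene | CCC/C=C/I | starting material
3 | 9-(10-bromodecyl)-9-borabicyclo[3.3.1]nonane | BrCCCCCCCCCCB1C2CCCC1CCC2 | intermediate
4 | (E)-1-bromopentadec-11-ene | CCC/C=C/CCCCCCCCCCBr | intermediate
5 | (E)-heptadec-13-en-1-yne | CCC/C=C/CCCCCCCCCCC#C | intermediate
6 | dimethyl[(1E,13E)-2-methylheptadeca-1,13-dien-1-yl]alane | CCC/C=C/CCCCCCCCCC/C(C)=C/[Al](C)C | intermediate
7 | lithium butyl(dimethyl)[(1E,13E)-2-methylheptadeca-1,13-dien-1-yl]alanate | [Li+].CCC/C=C/CCCCCCCCCC/C(C)=C/[Al-](C)(C)CCCC | intermediate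
8 | (3E,15E)-4-methylnonadeca-3,15-dien-1-ol | CCC/C=C/CCCCCCCCCC/C(C)=C/CCO | intermediate
9 | (3E,15E)-4-methylnonadeca-3,15-dienal | CCC/C=C/CCCCCCCCCC/C(C)=C/CC=O | intermediate
10 | (3E,15E)-4-methylnonadeca-3,15-dienoic acid | CCC/C=C/CCCCCCCCCC/C(C)=C/CC(=O)O | intermediate
11 | 2-[(2S,3S)-3-methyl-3-[(E)-pentadec-11-en-1-yl]oxiran-2-yl]acetic acid | CCC/C=C/CCCCCCCCCC[C@]1(C)O[C@H]1CC(=O)O | intermediate
12 | (4S,5R)-4-hydroxy-5-methyl-5-[(E)-pentadec-11-en-1-yl]oxolan-2-one | CCC/C=C/CCCCCCCCCC[C@@]1(C)OC(=O)C[C@@H]1O | intermediate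
13 | dilithium enolate-alkoxide (dianion) of 12 | [Li+].[Li+].CCC/C=C/CCCCCCCCCC[C@@]1(C)OC([O-])=C[C@@H]1[O-] | intermediate
14 | (3S,4S,5R)-4-hydroxy-3-(hydroxymethyl)-5-methyl-5-[(E)-pentadec-11-en-1-yl]oxolan-2-one | CCC/C=C/CCCCCCCCCC[C@@]1(C)OC(=O)[C@@H](CO)[C@@H]1O | target

**Step count**
Total steps: 6. Longest linear sequence: 6 (1 → 4 → 5 → 8 → 10 → 12 → 14).

**Steps most likely to fail**

Step 5 (the new reaction; face selectivity, site selectivity or turnover may fall short). The fallback uses known chemistry, sets out from 8 and comes back at 12. Hydroxyl-directed asymmetric epoxidation of the homoallylic alcohol (VO(Oi-Pr)3 2 mol %, C2-symmetric cyclohexane-1,2-diamine-derived bishydroxamic acid ligand 4 mol % in the antipode that gives the (2S,3S)-oxirane, cumene hydroperoxide, toluene, rt) gives 2-[(2S,3S)-3-methyl-3-[(E)-pentadec-11-en-1-yl]oxiran-2-yl]ethanol F1; the remote alkene carries no directing hydroxyl and is left. Buffered oxidation (TEMPO cat., NaClO2, NaOCl cat., MeCN, NaH2PO4/Na2HPO4 buffer pH 6.7, 35 °C) takes F1 through 2-[(2S,3S)-3-methyl-3-[(E)-pentadec-11-en-1-yl]oxiran-2-yl]acetaldehyde F2 to epoxy acid 11, which CSA (10 mol %, CH2Cl2, rt) closes to 12 as in step 5.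

Step 6 (gaseous formaldehyde polymerises, and the dianion may convert poorly or eliminate). The fallback sets out from 12 and comes back at 14. Dianion 13 is generated as before and alkylated instead with 4-methoxybenzyl chloromethyl ether (THF/DMPU, −78 to −40 °C; alkylation anti to the alkoxide) to give (3S,4S,5R)-4-hydroxy-3-{[(4-methoxybenzyl)oxy]methyl}-5-methyl-5-[(E)-pentadec-11-en-1-yl]oxolan-2-one F3. DDQ (CH2Cl2/NaH2PO4/Na2HPO4 buffer pH 7, 0 °C) then removes the 4-methoxybenzyl group without touching the alkene and gives 14.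

Step 4 (aldehyde 9 may isomerise to the conjugated enal before it is oxidised). The fallback avoids the alcohol oxidation altogether, sets out from 5 and comes back at 10. Enyne 5 is carboaluminated as in step 3 to alane 6, which is quenched with I2 (THF, −30 °C) to give (1E,13E)-1-iodo-2-methylheptadeca-1,13-diene F4. Negishi coupling with the commercial Reformatsky reagent BrZnCH2CO2Et (Pd(PPh3)4 5 mol %, THF/DMPU, 50 °C) gives ethyl (3E,15E)-4-methylnonadeca-3,15-dienoate F5, and LiOH (THF/H2O, rt) gives acid 10.

**Further compounds**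
F1 | step 5 | 2-[(2S,3S)-3-methyl-3-[(E)-pentadec-11-en-1-yl]oxiran-2-yl]ethanol | CCC/C=C/CCCCCCCCCC[C@]1(C)O[C@H]1CCO
F2 | step 5 | 2-[(2S,3S)-3-methyl-3-[(E)-pentadec-11-en-1-yl]oxiran-2-yl]acetaldehyde | CCC/C=C/CCCCCCCCCC[C@]1(C)O[C@H]1CC=O
F3 | step 6 | (3S,4S,5R)-4-hydroxy-3-{[(4-methoxybenzyl)oxy]methyl}-5-methyl-5-[(E)-pentadec-11-en-1-yl]oxolan-2-one | CCC/C=C/CCCCCCCCCC[C@@]1(C)OC(=O)[C@@H](COCc2ccc(OC)cc2)[C@@H]1O
F4 | step 4 | (1E,13E)-1-iodo-2-methylheptadeca-1,13-diene | CCC/C=C/CCCCCCCCCC/C(C)=C/I
F5 | step 4 | ethyl (3E,15E)-4-methylnonadeca-3,15-dienoate | CCC/C=C/CCCCCCCCCC/C(C)=C/CC(=O)OCC
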